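**Plan** (acyl chain C1–C20 from the ester carbonyl; alcohol chain C1′–C9′; ring C1″–C6″)

1. Retrosynthesis: the four Z-alkenes (C5–C15) are unmasked from alkynes. The acyl chain is then cut at C2–C3, each end carrying a CO2H that leaves as CO2: a C19 skipped tetraynoic acid and the hydrogen malonate of the diterpenol.
2. Further cuts: the malonate O–C(=O) bond (Meldrum's acid), the C8′–C9′ bond next to the ring (sulfone alkylation) and the propargylic CH2–C≡C bonds of the tetrayne.
3. Enabling feature: C2–C3 is an unbranched CH2–CH2 bond. C2 lies α to the ester carbonyl C1, so it can come from a malonic half ester. C3 is insulated by C4 from C5≡C6, and with C5≡C6 as an alkyne the C3 radical can neither cyclise nor lose geometry. The 2,6,6-trimethylcyclohex-2-ene ring and C1″ are remote and take no part.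
4. Forward: tetraynoic acid (steps 1–4). (S)-α-Cyclogeranyl sulfone (5–9) and a geraniol-derived C10 bromide (10–12) are joined and trimmed to the diterpenol (13–15), which is malonylated (16), coupled anodically with the acid (17) and semihydrogenated (18). No ring is formed; the ring is bought as 2,4,4-trimethylcyclohexenone.
5. Stereochemistry: C1″ (S) comes from a CBS reduction relayed by a suprafacial [2,3]-Wittig–Still shift. 2′E,6′E come from geraniol and an E-selective SeO2 oxidation. 5Z,8Z,11Z,14Z come from syn hydrogenation of the four alkynes.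

Key step: step 17

Remark: the ring carbon C1″ of the target is read as S; 10 and 12 are taken as catalogue compounds.

**Route**

Step 1
Reactants: 1 1-bromooct-2-yne; 2 ethynylmagnesium bromide
Product: 3 deca-1,4-diyne
Conditions: 2 (2.5 equiv), CuCl (cat.), THF, 0 °C → 50 °C; aq. NH4Cl
Reagents that add atoms: none
Why: Copper-catalysed SN2 coupling of an alkynyl Grignard reagent with a propargylic bromide is the classical entry to a terminal 1,4-diyne, and the excess of 2 should keep the product from reacting a second time.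

Step 2
Reactants: 4 methyl pent-4-ynoate; 5 1,4-dibromobut-2-yne
Product: 6 methyl 9-bromonona-4,7-diynoate
Conditions: 5 (4 equiv), CuI (cat.), K2CO3, n-Bu4NCl, DMF, rt, Ar
Reagents that add atoms: none
Why: Copper(I)/carbonate coupling of a terminal alkyne with a propargylic bromide tolerates the ester, and the excess of the symmetric dibromide should hold the reaction at mono-substitution.

Step 3
Reactants: 3 deca-1,4-diyne; 6 methyl 9-bromonona-4,7-diynoate
Product: 7 methyl nonadeca-4,7,10,13-tetraynoate
Conditions: CuI (cat.), K2CO3, n-Bu4NCl, DMF, rt, Ar, dark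
Reagents that add atoms: none
Why: The same copper(I)/carbonate propargyl–alkyne coupling joins the two diynes under conditions mild enough not to isomerise the skipped polyyne to allenes.

Step 4
Reactants: 7 methyl nonadeca-4,7,10,13-tetraynoate
Product: 9 nonadeca-4,7,10,13-tetraynoic acid, via lithium tetraynoate 8 (not isolated)
Conditions: LiOH, THF/H2O, 0 °C → rt, Ar; then 1 M HCl, 0 °C
Reagents that add atoms: lithium hydroxide, [Li+].[OH-]
Why: Mild saponification of a methyl ester, as practised on skipped polyynoates, frees the carboxyl group needed for the anodic coupling.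

Step 5
Reactants: 10 2,4,4-trimethylcyclohex-2-en-1-one
Product: 11 (1R)-2,4,4-trimethylcyclohex-2-en-1-ol
Conditions: (S)-2-methyl-CBS-oxazaborolidine (10 mol%), BH3·SMe2, THF, −20 °C; MeOH quench
Reagents that add atoms: none
Why: Corey–Bakshi–Shibata reduction, in which the ketone binds the catalyst with its larger α-methyl-substituted alkenyl arm away from the B-methyl group so that hydride is delivered to one face and C1 should be set as R.

Step 6
Reactants: 11 (1R)-2,4,4-trimethylcyclohex-2-en-1-ol; 12 tributyl(iodomethyl)stannane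
Product: 14 tributyl({[(1R)-2,4,4-trimethylcyclohex-2-en-1-yl]oxy}methyl)stannane, via potassium alkoxide 13 (not isolated)
Conditions: KH, THF, 0 °C → rt; then 12, rt
Reagents that add atoms: none
Why: Williamson etherification of the potassium alkoxide with the SN2-reactive α-stannyl iodide leaves the carbinol stereocentre untouched.

Step 7
Reactants: 14 tributyl({[(1R)-2,4,4-trimethylcyclohex-2-en-1-yl]oxy}methyl)stannane
Product: 16 (S)-α-cyclogeraniol, via lithiomethyl ether 15 (not isolated)
Conditions: n-BuLi, THF, −78 °C → −40 °C; H2O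
Reagents that add atoms: none
Why: [2,3]-Wittig–Still rearrangement, in which tin–lithium exchange gives the α-alkoxymethyllithium that shifts suprafacially from the pseudoaxial C1–O bond (favoured by A(1,2) strain with the C2 methyl group) to C3 on the same face, so the R carbinol centre should be relayed 1,3 into the S ring carbon bearing CH2OH.

Step 8
Reactants: 16 (S)-α-cyclogeraniol
Product: 17 phenyl [(1S)-2,6,6-trimethylcyclohex-2-en-1-yl]methyl sulfide
Conditions: PhSSPh, n-Bu3P, pyridine, rt → 50 °C
Reagents that add atoms: diphenyl disulfide, c1ccccc1SSc1ccccc1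
Why: Mitsunobu-type thioetherification, in which the alkoxyphosphonium ion is displaced by thiophenolate at the primary carbon without touching the ring stereocentre.

Step 9
Reactants: 17 phenyl [(1S)-2,6,6-trimethylcyclohex-2-en-1-yl]methyl sulfide
Product: 18 phenyl [(1S)-2,6,6-trimethylcyclohex-2-en-1-yl]methyl sulfone
Conditions: 30% H2O2, (NH4)6Mo7O24·4H2O (cat.), EtOH, 0 °C → rt
Reagents that add atoms: hydrogen peroxide, OO
Why: Molybdate-catalysed peroxide oxidation should take the sulfide to the sulfone much faster than it epoxidises the trisubstituted ring alkene.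

Step 10
Reactants: 19 geraniol
Product: 20 geranyl tert-butyldimethylsilyl ether
Conditions: TBSCl, imidazole, DMF, rt
Reagents that add atoms: tert-butyldimethylsilyl chloride, CC(C)(C)[Si](C)(C)Cl
Why: Standard silylation protects the allylic alcohol against the oxidation, bromination and carbanion steps that follow.

Step 11
Reactants: 20 geranyl tert-butyldimethylsilyl ether
Product: 21 (2E,6E)-8-[(tert-butyldimethylsilyl)oxy]-2,6-dimethylocta-2,6-dien-1-ol
Conditions: SeO2 (cat.), t-BuOOH, salicylic acid (cat.), CH2Cl2, 0 °C → rt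
Reagents that add atoms: tert-butyl hydroperoxide, CC(C)(C)OO (oxygen relayed by catalytic selenium dioxide, O=[Se]=O)
Why: Catalytic selenium dioxide allylic oxidation (ene reaction then [2,3] shift) attacks the more electron-rich distal trisubstituted alkene at its E-methyl group and should give the E-allylic alcohol.

Step 12
Reactants: 21 (2E,6E)-8-[(tert-butyldimethylsilyl)oxy]-2,6-dimethylocta-2,6-dien-1-ol
Product: 22 (2E,6E)-8-bromo-3,7-dimethylocta-2,6-dien-1-yl tert-butyldimethylsilyl ether
Conditions: CBr4, PPh3, CH2Cl2, −20 °C → 0 °C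
Reagents that add atoms: carbon tetrabromide, BrC(Br)(Br)Br
Why: Appel bromination converts the primary allylic alcohol into the bromide under neutral conditions without allylic transposition or loss of the silyl ether.

Step 13
Reactants: 18 phenyl [(1S)-2,6,6-trimethylcyclohex-2-en-1-yl]methyl sulfone; 22 (2E,6E)-8-bromo-3,7-dimethylocta-2,6-dien-1-yl tert-butyldimethylsilyl ether
Product: 24 C9′-phenylsulfonyl diterpenyl silyl ether (epimer mixture at C9′), via α-lithio sulfone 23 (not isolated)
Conditions: n-BuLi, THF/HMPA, −78 °C; then 22, −78 °C → −20 °C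
Reagents that add atoms: none
Why: Alkylation of the α-sulfonyl carbanion by SN2 at the primary allylic bromide forms C8′–C9′ with both E-alkenes untouched, and the new sulfonyl-bearing centre is an epimer mixture that the next step erases.

Step 14
Reactants: 24 C9′-phenylsulfonyl diterpenyl silyl ether
Product: 25 (2E,6E)-3,7-dimethyl-9-[(1S)-2,6,6-trimethylcyclohex-2-en-1-yl]nona-2,6-dien-1-yl tert-butyldimethylsilyl ether
Conditions: Na(Hg) (6%), Na2HPO4, MeOH/THF, −20 °C → 0 °C
Reagents that add atoms: none
Why: Reductive desulfonylation by electron transfer from sodium amalgam cleaves the C–S bond and methanol protonates the carbanion, while the phosphate buffer keeps the medium from isomerising the ring alkene.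

Step 15
Reactants: 25 (2E,6E)-3,7-dimethyl-9-[(1S)-2,6,6-trimethylcyclohex-2-en-1-yl]nona-2,6-dien-1-yl tert-butyldimethylsilyl ether
Product: 26 (2E,6E)-3,7-dimethyl-9-[(1S)-2,6,6-trimethylcyclohex-2-en-1-yl]nona-2,6-dien-1-ol
Conditions: TBAF, THF, 0 °C → rt
Reagents that add atoms: none
Why: Fluoride cleaves the Si–O bond under conditions that leave the acid-sensitive trisubstituted alkenes and the allylic stereocentre alone.

Step 16
Reactants: 26 (2E,6E)-3,7-dimethyl-9-[(1S)-2,6,6-trimethylcyclohex-2-en-1-yl]nona-2,6-dien-1-ol; 27 Meldrum's acid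
Product: 28 hydrogen malonate of 26
Conditions: 27 (1.0 equiv), toluene, 100 °C
Reagents that add atoms: none
Why: Alcoholysis of Meldrum's acid by the primary allylic alcohol with loss of acetone gives the malonic half ester directly, which installs C1 and C2 of the acyl chain together with the carboxyl handle for the anodic coupling.

Step 17
Reactants: 9 nonadeca-4,7,10,13-tetraynoic acid; 28 hydrogen malonate of 26
Product: 31 diterpenyl icosa-5,8,11,14-tetraynoate, via tetraynyl radical 29 (not isolated), via ester-methyl radical 30 (not isolated)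
Conditions: undivided cell, Pt anode and cathode, 9 (4 equiv), 28 (1 equiv), KOH (partial neutralisation), MeOH, constant current ca. 150 mA cm−2, 10–15 °C, Ar
Reagents that add atoms: none
Why: Mixed Kolbe electrolysis: at the platinum anode under high current density each carboxylate is oxidised by one electron, the acyloxy radicals lose CO2, and the primary radicals 29 and 30, born side by side in the carboxylate layer, combine to form the C2–C3 bond. The closest known reaction type is the anodic heterocoupling of an alkanoic acid with a malonic acid half ester, a two-carbon chain extension to an alkyl acetate. No ring is closed and no stereocentre is formed; the S ring carbon and the 2′E,6′E alkenes are remote spectators. The step needs cross- over homocoupling, which is biased by the fourfold excess of the simpler acid 9 (the symmetric C36 octayne and the succinate differ widely from 31 in polarity), and radical over cation chemistry, which is secured because both radicals are primary and the α-ester radical 30 is electron-poor. It also needs 29 to stay intact: as an alk-3-ynyl radical it has no double-bond geometry to lose and its linear triple bonds forbid 3-exo and 6-exo closure, whereas the alk-3-enyl radical of the corresponding Z-tetraene acid could scramble C5=C6 through a cyclopropylmethyl radical. Radical 30 should not close 5-exo onto C2′=C3′ because the ester prefers its s-trans conformation, and the trisubstituted alkenes should be spared because adsorbed carboxylate dominates the anode surface.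

Step 18
Reactants: 31 diterpenyl icosa-5,8,11,14-tetraynoate
Product: 32 CNP0207506.1
Conditions: H2 (1 atm), Lindlar catalyst, quinoline, EtOAc/hexane, 0–10 °C, stopped after uptake of 4 equiv
Reagents that add atoms: none
Why: Lindlar cis-semihydrogenation delivers both hydrogens from the catalyst surface to one face of each alkyne and should set 5Z,8Z,11Z,14Z at once, while the poisoned catalyst leaves the trisubstituted alkenes and the allylic ester alone.

**Compound list**

1 | 1-bromooct-2-yne | CCCCCC#CCBr | starting material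
2 | ethynylmagnesium bromide | C#C[Mg]Br | starting material
3 | deca-1,4-diyne | CCCCCC#CCC#C | intermediate
4 | methyl pent-4-ynoate | COC(=O)CCC#C | starting material
5 | 1,4-dibromobut-2-yne | BrCC#CCBr | starting material
6 | methyl 9-bromonona-4,7-diynoate | COC(=O)CCC#CCC#CCBr | intermediate
7 | methyl nonadeca-4,7,10,13-tetraynoate | CCCCCC#CCC#CCC#CCC#CCCC(=O)OC | intermediate
8 | lithium nonadeca-4,7,10,13-tetraynoate | [Li+].[O-]C(=O)CCC#CCC#CCC#CCC#CCCCCC | intermediate
9 | nonadeca-4,7,10,13-tetraynoic acid | CCCCCC#CCC#CCC#CCC#CCCC(=O)O | intermediate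
10 | 2,4,4-trimethylcyclohex-2-en-1-one | CC1=CC(C)(C)CCC1=O | starting material
11 | (1R)-2,4,4-trimethylcyclohex-2-en-1-ol | O[C@H]1C(C)=CC(C)(C)CC1 | intermediate
12 | tributyl(iodomethyl)stannane | CCCC[Sn](CCCC)(CCCC)CI | starting material
13 | potassium (1R)-2,4,4-trimethylcyclohex-2-en-1-olate | [K+].[O-][C@H]1C(C)=CC(C)(C)CC1 | intermediate
14 | tributyl({[(1R)-2,4,4-trimethylcyclohex-2-en-1-yl]oxy}methyl)stannane | CCCC[Sn](CCCC)(CCCC)CO[C@H]1C(C)=CC(C)(C)CC1 | intermediate
15 | ({[(1R)-2,4,4-trimethylcyclohex-2-en-1-yl]oxy}methyl)lithium | [Li]CO[C@H]1C(C)=CC(C)(C)CC1 | intermediate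
16 | [(1S)-2,6,6-trimethylcyclohex-2-en-1-yl]methanol, (S)-α-cyclogeraniol | OC[C@@H]1C(C)=CCCC1(C)C | intermediate
17 | phenyl [(1S)-2,6,6-trimethylcyclohex-2-en-1-yl]methyl sulfide | c1ccccc1SC[C@@H]1C(C)=CCCC1(C)C | intermediate
18 | phenyl [(1S)-2,6,6-trimethylcyclohex-2-en-1-yl]methyl sulfone | O=S(=O)(C[C@@H]1C(C)=CCCC1(C)C)c1ccccc1 | intermediate
19 | geraniol | CC(C)=CCC/C(C)=C/CO | starting material
20 | tert-butyl{[(2E)-3,7-dimethylocta-2,6-dien-1-yl]oxy}dimethylsilane | CC(C)=CCC/C(C)=C/CO[Si](C)(C)C(C)(C)C | intermediate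
21 | (2E,6E)-8-[(tert-butyldimethylsilyl)oxy]-2,6-dimethylocta-2,6-dien-1-ol | OC/C(C)=C/CC/C(C)=C/CO[Si](C)(C)C(C)(C)C | intermediate
22 | {[(2E,6E)-8-bromo-3,7-dimethylocta-2,6-dien-1-yl]oxy}(tert-butyl)dimethylsilane | BrC/C(C)=C/CC/C(C)=C/CO[Si](C)(C)C(C)(C)C | intermediate
23 | lithio(phenylsulfonyl)[(1S)-2,6,6-trimethylcyclohex-2-en-1-yl]methane | [Li]C([C@@H]1C(C)=CCCC1(C)C)S(=O)(=O)c1ccccc1 | intermediate
24 | tert-butyl{[(2E,6E,9RS)-3,7-dimethyl-9-(phenylsulfonyl)-9-[(1S)-2,6,6-trimethylcyclohex-2-en-1-yl]nona-2,6-dien-1-yl]oxy}dimethylsilane | CC(C)(C)[Si](C)(C)OC/C=C(\C)CC/C=C(\C)CC([C@@H]1C(C)=CCCC1(C)C)S(=O)(=O)c1ccccc1 | intermediate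
25 | tert-butyl{[(2E,6E)-3,7-dimethyl-9-[(1S)-2,6,6-trimethylcyclohex-2-en-1-yl]nona-2,6-dien-1-yl]oxy}dimethylsilane | CC(C)(C)[Si](C)(C)OC/C=C(\C)CC/C=C(\C)CC[C@@H]1C(C)=CCCC1(C)C | intermediate
26 | (2E,6E)-3,7-dimethyl-9-[(1S)-2,6,6-trimethylcyclohex-2-en-1-yl]nona-2,6-dien-1-ol | OC/C=C(\C)CC/C=C(\C)CC[C@@H]1C(C)=CCCC1(C)C | intermediate
27 | Meldrum's acid (2,2-dimethyl-1,3-dioxane-4,6-dione) | CC1(C)OC(=O)CC(=O)O1 | starting material
28 | 3-{[(2E,6E)-3,7-dimethyl-9-[(1S)-2,6,6-trimethylcyclohex-2-en-1-yl]nona-2,6-dien-1-yl]oxy}-3-oxopropanoic acid | OC(=O)CC(=O)OC/C=C(\C)CC/C=C(\C)CC[C@@H]1C(C)=CCCC1(C)C | intermediate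
29 | octadeca-3,6,9,12-tetrayn-1-yl radical | [CH2]CC#CCC#CCC#CCC#CCCCCC | intermediate
30 | 2-{[(2E,6E)-3,7-dimethyl-9-[(1S)-2,6,6-trimethylcyclohex-2-en-1-yl]nona-2,6-dien-1-yl]oxy}-2-oxoethyl radical | [CH2]C(=O)OC/C=C(\C)CC/C=C(\C)CC[C@@H]1C(C)=CCCC1(C)C | intermediate
31 | (2E,6E)-3,7-dimethyl-9-[(1S)-2,6,6-trimethylcyclohex-2-en-1-yl]nona-2,6-dien-1-yl icosa-5,8,11,14-tetraynoate | CCCCCC#CCC#CCC#CCC#CCCCC(=O)OC/C=C(\C)CC/C=C(\C)CC[C@@H]1C(C)=CCCC1(C)C | intermediate
32 | (2E,6E)-3,7-dimethyl-9-[(1S)-2,6,6-trimethylcyclohex-2-en-1-yl]nona-2,6-dien-1-yl (5Z,8Z,11Z,14Z)-icosa-5,8,11,14-tetraenoate, CNP0207506.1 | CCCCC/C=C\C/C=C\C/C=C\C/C=C\CCCC(=O)OC/C=C(\C)CC/C=C(\C)CC[C@@H]1C(C)=CCCC1(C)C | target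

**Totals**

Total step count: 18. Longest linear sequence: 11 steps (steps 5–9, then 13–18).

**Steps most likely to fail**

1. Step 17 (anodic heterocoupling). What may go wrong: the two homocouplings dominate statistically, the trisubstituted alkenes or the skipped polyyne are over-oxidised at the anode, or the 1,4-diyne units isomerise in the partly neutralised methanol. Fallback: the bond is made by two-electron chemistry, setting out from 28, 3 and 5 and returning to the route at 32. But-3-yn-1-ol F1 is coupled with excess 5 (CuI, K2CO3, n-Bu4NCl, DMF) to 8-bromoocta-3,6-diyn-1-ol F2, and F2 with 3 under the same conditions to octadeca-3,6,9,12-tetrayn-1-ol F3. Lindlar semihydrogenation should give (3Z,6Z,9Z,12Z)-octadeca-3,6,9,12-tetraen-1-ol F4, and I2/PPh3/imidazole the iodide (3Z,6Z,9Z,12Z)-1-iodooctadeca-3,6,9,12-tetraene F5. Half ester 28 is deprotonated twice (LDA, THF/HMPA, −78 °C) to the dilithium dianion of 28 F6, which is alkylated with F5 to the 2-alkylmalonic half ester F7 (epimer mixture). Heating (toluene, 100 °C) should decarboxylate F7 to 32, so step 18 is not needed on this path.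

2. Step 18 (fourfold semihydrogenation on the full ester). What may go wrong: over-reduction to saturated segments, incomplete reduction leaving enynes, Z-to-E isomerisation on the catalyst, or hydrogenolysis of the allylic C–O bond, all giving near-isomers that cannot be removed at the last stage. Fallback: the reduction is moved to the simple ester, setting out from 7 and returning at 32. Compound 7 is semihydrogenated (Lindlar/quinoline or P-2 nickel, H2) to methyl (4Z,7Z,10Z,13Z)-nonadeca-4,7,10,13-tetraenoate F8, which can be purified on silver nitrate–silica. Saponification (LiOH, THF/H2O) gives (4Z,7Z,10Z,13Z)-nonadeca-4,7,10,13-tetraenoic acid F9, and mixed Kolbe electrolysis of F9 with 28 under the conditions of step 17 should give 32 directly. The price is possible Z/E leakage at the 4-ene of the alk-3-enyl radical, to be held down by high current density.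

3. Step 7 ([2,3]-Wittig–Still shift). What may go wrong: a competing [1,2] shift or simple protonation of the carbanion, because the receiving carbon is flanked by the quaternary centre, and with it erosion of the chirality transfer. Fallback: a neutral thermal rearrangement, setting out from 11 and returning at 16. Alcohol 11 is heated with N,N-dimethylformamide dimethyl acetal (xylene, 140 °C, sealed tube); the amide-acetal [2,3] rearrangement, again suprafacial, should give (1S)-N,N,2,6,6-pentamethylcyclohex-2-ene-1-carboxamide F10, which lithium amidotrihydroborate (THF, 0 °C → rt) reduces to 16.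

**Further compounds**

F1 | step 17 | but-3-yn-1-ol | C#CCCO
F2 | step 17 | 8-bromoocta-3,6-diyn-1-ol | OCCC#CCC#CCBr
F3 | step 17 | octadeca-3,6,9,12-tetrayn-1-ol | CCCCCC#CCC#CCC#CCC#CCCO
F4 | step 17 | (3Z,6Z,9Z,12Z)-octadeca-3,6,9,12-tetraen-1-ol | CCCCC/C=C\C/C=C\C/C=C\C/C=C\CCO
F5 | step 17 | (3Z,6Z,9Z,12Z)-1-iodooctadeca-3,6,9,12-tetraene | CCCCC/C=C\C/C=C\C/C=C\C/C=C\CCI
F6 | step 17 | dilithium dianion of 28 | [Li+].[Li+].[O-]C(=O)[CH-]C(=O)OC/C=C(\C)CC/C=C(\C)CC[C@@H]1C(C)=CCCC1(C)C
F7 | step 17 | 2-[(3Z,6Z,9Z,12Z)-octadeca-3,6,9,12-tetraen-1-yl]malonic acid mono[(2E,6E)-3,7-dimethyl-9-[(1S)-2,6,6-trimethylcyclohex-2-en-1-yl]nona-2,6-dien-1-yl] ester | CCCCC/C=C\C/C=C\C/C=C\C/C=C\CCC(C(=O)O)C(=O)OC/C=C(\C)CC/C=C(\C)CC[C@@H]1C(C)=CCCC1(C)C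
F8 | step 18 | methyl (4Z,7Z,10Z,13Z)-nonadeca-4,7,10,13-tetraenoate | CCCCC/C=C\C/C=C\C/C=C\C/C=C\CCC(=O)OC
F9 | step 18 | (4Z,7Z,10Z,13Z)-nonadeca-4,7,10,13-tetraenoic acid | CCCCC/C=C\C/C=C\C/C=C\C/C=C\CCC(=O)O
F10 | step 7 | (1S)-N,N,2,6,6-pentamethylcyclohex-2-ene-1-carboxamide | CN(C)C(=O)[C@@H]1C(C)=CCCC1(C)C
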